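If the flat ends of the earlier runs are equilibrium and not a stalled reaction, then at such an end J and D stand in the ratio of free [Z] to one fixed concentration.

in all of them: G 2.6 mM; Q 3.5 mM

| flask | D | Z | remark | time |
|---|---|---|---|---|
| Monday's | 0.20 M | 0.16 M | run made earlier |  |
| Friday's | 0.20 M | 0.11 M | run made earlier |  |
| Tuesday's | 0.20 M | 0.24 M | run made earlier |  |
| Saturday's | 0.10 M | 0.16 M | run made earlier |  |
| alpha | 0.20 M | 0.160 M | a closed flask charged with all of it at once and left for 8.0 min | 8.0 min |
| theta | 0.20 M (fed, over 4.00 min) | 0.160 M | a stirred flask in which D is dosed at a steady rate over 4.00 min without added volume, worked up at 8.0 min | 8.0 min |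
| epsilon | 0.20 M | 0.160 M | a single well-mixed tank run continuously and read at steady state, 24.0 min in it on average |  |
| zeta | 0.20 M | 0.160 M | one stirred flow tank at steady state, fed with the mixture as stated, mean residence time 8.0 min |  |

| run | time / min | J / % | D / % |
|---|---|---|---|
| Monday's | 0.250 | 18.9 | 81.1 |
| Monday's | 0.667 | 23.3 | 75.7 |
| Monday's | 1.33 | 25.9 | 74.7 |
| Monday's | 2.00 | 26.1 | 73.7 |
| Monday's | 3.00 | 26.5 | 74.0 |
| Monday's | 4.00 | 26.8 | 73.0 |
| Monday's | 5.00 | 25.6 | 73.9 |
| Friday's | 0.417 | 14.5 | 85.0 |
| Friday's | 0.667 | 16.4 | 83.1 |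
| Friday's | 0.833 | 17.3 | 82.5 |
| Friday's | 1.33 | 18.4 | 81.8 |
| Friday's | 2.00 | 18.8 | 82.0 |
| Friday's | 3.00 | 18.9 | 81.6 |
| Friday's | 5.00 | 19.1 | 80.9 |
| Tuesday's | 0.667 | 33.3 | 67.1 |
| Tuesday's | 1.33 | 35.2 | 64.8 |
| Tuesday's | 2.00 | 35.6 | 64.2 |
| Tuesday's | 3.00 | 35.8 | 65.4 |
| Tuesday's | 4.00 | 36.0 | 65.0 |
| Tuesday's | 5.00 | 35.9 | 64.6 |
| Saturday's | 0.417 | 22.8 | 76.6 |
| Saturday's | 0.667 | 26.2 | 73.8 |
| Saturday's | 1.33 | 28.7 | 71.2 |
| Saturday's | 2.50 | 30.5 | 70.4 |
| Saturday's | 5.00 | 29.6 | 69.8 |

(readings scatter by 0.5 percentage points)

- the stated concentrations are those of everything mixed, before any reaction; amounts are the same in each set-up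
- the numbers in the tables scatter with a standard deviation of 0.5 percentage points
- the feed brings no volume worth counting
- the earlier runs were made in a closed, stirred flask

- the set-up with the highest amount of J at the outlet or at the end, in percent of the D put in ("none" if the first two lie within 2 percentage points) (alpha / theta / epsilon / zeta / none)
- amount of J at the outlet or at the end, in percent of the D put in, alpha
- amount of J at the outlet or at the end, in percent of the D put in, theta
- amount of J at the outlet or at the end, in percent of the D put in, epsilon
- amount of J at the outlet or at the end, in percent of the D put in, zeta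

The symmetric case gives the zero of the scale. The even-split level of Z is the free [Z] at which [J] equals [D], the reciprocal of the quotient [J]/([D][Z]). Tuesday's reading at 4.00 min gives it as 0.303 M. Friday's last reading, with a different charge of Z, gives 0.304 M. Alpha is charged with 0.160 M of Z, below that level, so D should stay the larger part. Solving the balance with this level gives 0.0524 M of J, or 26.2 % of the D.

Now the question turned round. Alpha and theta hold the same amounts, so a gap above 2 percentage points needs theta to stand that far short at 8.0 min. Monday's reading at 1.33 min, from a flask starting without J, lay 0.29 points below this ceiling, with a scatter of 0.5 points on it, and that time is shorter than the 4.00 min theta has after its feed. The readings stop at 5.00 min, earlier than 8.0 min, so theta's last stretch is the thing to watch.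

The forecast gives alpha 26.3 %, theta 26.1 %, epsilon 25.8 % and zeta 24.9 %, with best none, on the ground that “The plateaus are set by equilibrium, not by the reaction stalling.”

    G + Q ⇌ E (K = 4800 M⁻¹, k = 100 M⁻¹ s⁻¹)
    D + Z + G ⇌ J + G, rate k2*[D]*[Z]*[G] forward; the back reaction follows from the equilibrium constant (K = 3.30 M⁻¹, k = 170 M⁻² s⁻¹)

Alpha ends at 26.2 %, theta at 26.2 %, epsilon at 25.7 % and zeta at 24.8 %, so best is none. In alpha the relaxation half-life of D + Z and J, both ways together, is 0.332 min, shorter than the 8.0 min allowed, which is thermodynamic control. Free Z of 0.108 M over the even-split level 0.303 M gives 0.355, and alpha's J over D is 0.355. The neighbour charged with 0.64 M of Z ends with free Z of 0.514 M, above that level, which gives 1.70, and its J of 62.9 % over D of 37.1 % is 1.70.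

All runs are calculated for substances that don't exist.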